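In a one-step world a reversible reaction of first order both ways is a lag with a single time constant and a single final ratio, and its end is read from the fraction left; this flask is a chain of such lags with a solid attached to one link.

    substrate ⇌ intermediate (K1 = 1.2, k1 = 0.036 /s)
    intermediate ⇌ target (K2 = 1.5, k2 = 0.010 /s)
    target ⇌ isomer of the product (K3 = 0.79, k3 = 0.034 /s)
    crystals ⇌ target, rate k4*(cs4 - [target]) while solid is left; crystals form when [target] > cs4 (cs4 = 0.032 mM, k4 = 4.1 /s)
    substrate ⇌ dormant form (K5 = 0.43, k5 = 0.036 /s)

substrate 0.0010 M; time 4.0 h

* why nothing more happens at 4.0 h, or that something still does (it is still moving / forward and back rates have come level)
* conversion of substrate at 4.0 h
* amount of target at 4.0 h, in percent of the substrate charged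

- what is said of target includes crystals
- crystals is a solid; its amount is given per volume of the solution
- what has gone from substrate into another species counts as reacted, even if it can come back
- the reaction counts as stopped when no species that holds the substrate changes by six tenths of a point or more over the second half of the time
- run time (flask): 4.0 h

Without the solid, the equilibrium constants of this flask would put 30.8 % of the charge into dissolved target, more than the 3.20 % that the solubility allows, so crystals form. While they last, dissolved target stands at 3.20 %, and the other dissolved forms follow from it through the constants: isomer of the product by its constant, intermediate by the inverse of the second constant, and substrate by the inverse of the first as well, at 1.78 %, with dormant form in its ratio to substrate. These forms, dissolved target included, sum to 10.4 % of the charge. This sum is the solution share, the fraction of the charge left dissolved while crystals stand. The remaining 89.6 % is crystals. Conversion is then one minus the substrate fraction, 98.2 %, and target, being crystals plus dissolved target, is 92.8 %.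

The weak link is the assumption that this state is reached in 4.0 h. The relaxation half-lives of the step from substrate to intermediate and of the step from target to isomer of the product, and the forward half-life of substrate by the step to dormant form, are each shorter than the 0.693 min relaxation half-life of the step from intermediate to target, which makes that step the rate-limiting step. Substrate, intermediate and dormant form therefore drain as one pool, through the intermediate's share of it, 45.6 %. The pool's half-life is 2.53 min, and 4.0 h holds 94.9 of them, so forward and back rates should be level by then.

The forecast gives 98.2 % conversion, 92.8 % target and the verdict that forward and back rates have come level, on the ground that “equilibrium is fully reached”.

The simulation gives 98.2 % conversion and 92.8 % target, and in it forward and back rates have come level. Over the second half of the time, the largest change of the share of a substrate, an intermediate or a product is 0 percentage points. In a neighbour flask charged with 2.5 × 10⁻⁴ M, the dissolved amounts reckoned above stay the same while the charge shrinks, so the solution share grows to 41.6 %, substrate to 7.11 %, and target falls to 71.2 %. That neighbour flask reads, at 4.00 h, substrate 7.11 %, crystals 58.4 % and target 71.2 %.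

The constants used here are assumed; the flask was simulated.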